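(The numbers in the tables stem from a simulated flask for substances that don't exist.)

Take the balance of the solid substrate first: what has left the solid and is not dissolved has been consumed.

- ash: solid substrate 0.15 M; solid reagent 0.15 M; the very flask that is asked about, followed so far
- flask: solid substrate 0.15 M; solid reagent 0.150 M; time 3.0 min

ash run (percent of the solid substrate charged)

| time / s | target / % | dissolved substrate / % | solid substrate / % |
|---|---|---|---|
| 15.0 | 0.4 | 3.1 | 95.3 |
| 30.0 | 1.2 | 3.1 | 93.5 |
| 50.0 | 2.9 | 3.8 | 90.0 |
| 60.0 | 4.3 | 2.7 | 89.4 |
| 80.0 | 6.5 | 3.5 | 85.6 |
| 90.0 | 7.0 | 3.7 | 83.1 |

(standard deviation of a reading: 0.3 percentage points)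

1. target present at 3.0 min, in percent of the solid substrate charged
2. dissolved substrate present at 3.0 min, in percent of the solid substrate charged

- at the start none of the solid substrate is in solution
- at the start none of the solid reagent is in solution
- dissolved substrate means what is dissolved; the solid is not counted in it
- a reading or a percentage of target counts all its forms, free or not

At 90.0 s the ash run, which is the asked flask followed so far, holds 83.1% as solid and 3.7% dissolved, so 13.2% of the charge has been consumed. Multiplied by the charge and divided by the time, that is 0.0132 M/min, which I call the drain: molar solid substrate consumed per minute. Held for 3.0 min, it takes 0.0396 M, less than the 0.15 M charged, so by my reckoning solid remains at the asked time.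

Two chemists read these runs differently. The first sees a saturated solution fed by solid, a steady zero-order drain, and forecasts 20% target and 3.3% dissolved substrate, “as expected for a zero-order reaction from saturated solutions”. The second watches the target, which grew 3.58 times from 30.0 s to 60.0 s, close to the 4.00 of a square law in time; carried on from 90.0 s, that law gives 28.0%. The first replies that from 60.0 s to 90.0 s the target grew 1.63 times, less than the 2.25 the square law needs.

The flask gives 18.7% target and 3.25% dissolved substrate, so its target lies nearer the first chemist's number than the second's; the square law's region is the readings up to 60.0 s.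

    solid substrate ⇌ dissolved substrate, rate k1*(cs1 - [dissolved substrate]) while solid is left; crystals form when [dissolved substrate] > cs1 (solubility = 5.00 mM, k = 2.62 /s)
    dissolved substrate + coupling partner → target (k = 0.624 /M/s)
    2 dissolved substrate → side product A (k = 1.60 /M/s)
    solid product ⇌ target, rate k4*(cs4 - [target]) while solid is left; crystals form when [target] > cs4 (solubility = 48.0 mM, k = 0.988 /s)
    solid substrate + target → side product B (k = 0.0211 /M/s)
    solid reagent ⇌ coupling partner, rate k6*(cs6 - [coupling partner]) while solid is left; crystals form when [coupling partner] > cs6 (solubility = 0.0950 M, k = 0.0180 /s)

Over 3.0 min the flask's mean drain was 0.0173 M/min, above the 0.0132 M/min read at 90.0 s, with 62.1% still solid. Now charge the neighbouring flask with 0.037 M of solid substrate. At 0.0132 M/min that charge lasts 2.80 min, less than the 3.0 min allowed. At 3.0 min the neighbouring flask holds 0% solid substrate, 0.924% dissolved substrate and 68.6% target.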